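Everything rests on cutting the O1–C2 bond of the 1,4-dioxane ring (ring B). C2 carries ring oxygen O1, which sits on the benzo ring (ring A) para to the propenal chain, and an exocyclic CH2OH: the oxygen pattern of a terminal epoxide opened at its inner carbon. The key step exploits this: the ring A phenoxide opens such an epoxide intramolecularly, which closes ring B, sets C2 by inversion trans to the C3 aryl group and frees the CH2OH arm in one operation. The precursor is a phenol–epoxide whose O4–C3 benzylic ether and two stereocentres stem from one Sharpless epoxidation; its ring A formyl group is later extended by two carbons.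

Key step: step 9

Remark on the chemistry: ring C is the dimethoxyphenyl ring; the target is read from its SMILES as the (2S,3S) trans isomer, and D-(−)-diethyl tartrate is assumed to epoxidise the sinapyl-type alcohol with the same facial sense as (E)-cinnamyl alcohol, giving the (2R,3R) epoxy alcohol.

Step 1
Reactants: 1 syringaldehyde (4-hydroxy-3,5-dimethoxybenzaldehyde)
Product: 2 3,5-dimethoxy-4-(methoxymethoxy)benzaldehyde
Conditions: MOMCl, iPr2NEt, CH2Cl2, 0 °C → rt
Reagents that add atoms: chloromethyl methyl ether (MOMCl), COCCl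
Why: Williamson-type O-alkylation of the phenol with the reactive α-chloro ether masks the ring C hydroxyl as an acetal that survives hydride, base and zerovalent palladium, blocks quinone methide formation from the later benzylic ether under base, and is removable in mild acid at the end.

Step 2
Reactants: 2 3,5-dimethoxy-4-(methoxymethoxy)benzaldehyde; 3 triethyl phosphonoacetate
Product: 4 ethyl (2E)-3-[3,5-dimethoxy-4-(methoxymethoxy)phenyl]prop-2-enoate
Conditions: NaH, THF, 0 °C → rt
Reagents that add atoms: none
Why: Horner–Wadsworth–Emmons olefination of a non-enolisable aryl aldehyde with the stabilised phosphonate anion should give the (E)-cinnamate through the thermodynamically preferred elimination pathway.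

Step 3
Reactants: 4 ethyl (2E)-3-[3,5-dimethoxy-4-(methoxymethoxy)phenyl]prop-2-enoate
Product: 5 (2E)-3-[3,5-dimethoxy-4-(methoxymethoxy)phenyl]prop-2-en-1-ol
Conditions: iBu2AlH (2.5 equiv), CH2Cl2, −78 °C; aq. KNaC4H4O6 (potassium sodium tartrate) work-up
Reagents that add atoms: none
Why: DIBAL reduction of the conjugated ester proceeds by twofold 1,2-hydride delivery at low temperature and should leave the alkene geometry and the acetal untouched.

Step 4
Reactants: 5 (2E)-3-[3,5-dimethoxy-4-(methoxymethoxy)phenyl]prop-2-en-1-ol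
Product: 6 [(2R,3R)-3-[3,5-dimethoxy-4-(methoxymethoxy)phenyl]oxiran-2-yl]methanol
Conditions: Ti(OiPr)4 (10 mol%), D-(−)-diethyl tartrate (12 mol%), t-BuOOH (2 equiv, in decane), 4 Å molecular sieves, CH2Cl2, −20 °C
Reagents that add atoms: tert-butyl hydroperoxide, CC(C)(C)OO
Why: Sharpless asymmetric epoxidation, in which the titanium–D-(−)-tartrate complex binds the allylic alcohol and the hydroperoxide and delivers oxygen to one alkene face, so that the (E)-alkene should give the trans epoxide with both stereocentres (2R,3R) set by the tartrate, while sieves and a non-acidic work-up protect the benzylic epoxide.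

Step 5
Reactants: 7 3,4-dihydroxybenzaldehyde
Product: 8 3-hydroxy-4-(prop-2-en-1-yloxy)benzaldehyde
Conditions: allyl bromide (1.1 equiv), NaHCO3, DMF, 40 °C
Reagents that add atoms: allyl bromide, C=CCBr
Why: Williamson ether synthesis under weak base, in which hydrogencarbonate ionises only the more acidic hydroxyl para to the formyl group, so that the 4-hydroxyl is allylated and the hydroxyl meta to the formyl group stays free as the later nucleophile.

Step 6
Reactants: 6 [(2R,3R)-3-[3,5-dimethoxy-4-(methoxymethoxy)phenyl]oxiran-2-yl]methanol; 8 3-hydroxy-4-(prop-2-en-1-yloxy)benzaldehyde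
Product: 9 3-{[(1S,2R)-1-[3,5-dimethoxy-4-(methoxymethoxy)phenyl]-2,3-dihydroxypropyl]oxy}-4-(prop-2-en-1-yloxy)benzaldehyde
Conditions: 8 (2.5 equiv), NaOH (2.0 equiv), H2O/1,4-dioxane, 70 °C
Reagents that add atoms: none
Why: SN2 opening of a 2,3-epoxy alcohol by a phenoxide at C3, the mode established for 3-arylglycidols in aqueous base, where benzylic activation of C3 and inductive deactivation of C2 by the CH2OH group direct the attack, inversion at C3 sets the (S) benzylic ether centre and the (R) carbinol centre is carried over unchanged from the epoxide.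

Step 7
Reactants: 9 3-{[(1S,2R)-1-[3,5-dimethoxy-4-(methoxymethoxy)phenyl]-2,3-dihydroxypropyl]oxy}-4-(prop-2-en-1-yloxy)benzaldehyde
Product: 11 3-{(S)-[3,5-dimethoxy-4-(methoxymethoxy)phenyl][(2R)-oxiran-2-yl]methoxy}-4-(prop-2-en-1-yloxy)benzaldehyde, via primary monotosylate 10 (not isolated)
Conditions: TsCl (1.05 equiv), Et3N, Bu2SnO (2 mol%), CH2Cl2, 0 °C → rt; then K2CO3, MeOH, rt (one pot)
Reagents that add atoms: none
Why: Tin-catalysed regioselective sulfonylation of a 1,2-diol (stannylene acetal activation) should tosylate only the primary hydroxyl, and carbonate then closes the epoxide by intramolecular Williamson displacement at the primary carbon, so the C–O bond at the secondary carbon is never broken and its (R) configuration is retained.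

Step 8
Reactants: 11 3-{(S)-[3,5-dimethoxy-4-(methoxymethoxy)phenyl][(2R)-oxiran-2-yl]methoxy}-4-(prop-2-en-1-yloxy)benzaldehyde
Product: 12 4-hydroxy-3-{(S)-[3,5-dimethoxy-4-(methoxymethoxy)phenyl][(2R)-oxiran-2-yl]methoxy}benzaldehyde
Conditions: Pd(PPh3)4 (5 mol%), N-methylaniline (3 equiv), THF, rt
Reagents that add atoms: none
Why: Tsuji–Trost deallylation, in which zerovalent palladium ionises the allyl aryl ether to a π-allyl complex with the stabilised 4-formylphenoxide as leaving group and N-methylaniline captures the allyl unit, this amine being too weakly basic to ionise the freed phenol, so the epoxide should stay closed and the aldehyde and acetal untouched.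

Step 9
Reactants: 12 4-hydroxy-3-{(S)-[3,5-dimethoxy-4-(methoxymethoxy)phenyl][(2R)-oxiran-2-yl]methoxy}benzaldehyde
Product: 13 (2S,3S)-3-[3,5-dimethoxy-4-(methoxymethoxy)phenyl]-2-(hydroxymethyl)-2,3-dihydro-1,4-benzodioxine-6-carbaldehyde
Conditions: K2CO3 (1.2 equiv), DMF (0.05 M), 60 °C
Reagents that add atoms: none
Why: Carbonate ionises the ring A hydroxyl para to the formyl group, and this phenoxide displaces the epoxide oxygen from the inner (secondary) epoxide carbon by backside attack, so that the O1–C2 bond forms while the departing oxygen becomes the primary alkoxide, protonated to the CH2OH arm. The closest known reaction type is the base-induced cyclisation of catechol monoglycidyl ethers to 2-(hydroxymethyl)-1,4-benzodioxanes, of which 12 is the homologue bearing an aryl group on the carbon next to the ether oxygen. Ring B closes in the 6-exo-tet mode. The new stereocentre C2 is under substrate control: the (R) epoxide carbon laid down by the Sharpless epoxidation is inverted to (S), and since C3 was itself inverted when the benzylic ether was made, the trans epoxide should end as the trans (2S,3S) dioxane, with C3 untouched in this step. The step needs attack at the inner instead of the terminal carbon and complete inversion; the first is secured by the six-membered transition state being favoured over the seven-membered one that would lead to a benzodioxepine, the second by the fact that C2 is neither benzylic nor otherwise able to ionise, so only SN2 displacement is open to it. Moderate dilution keeps intermolecular phenoxide–epoxide coupling in check, and the opened alkoxide cannot close back to an epoxide, so the cyclisation is not reversible.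

Step 10
Reactants: 13 (2S,3S)-3-[3,5-dimethoxy-4-(methoxymethoxy)phenyl]-2-(hydroxymethyl)-2,3-dihydro-1,4-benzodioxine-6-carbaldehyde; 14 (triphenylphosphoranylidene)acetaldehyde
Product: 15 (2E)-3-[(2S,3S)-3-[3,5-dimethoxy-4-(methoxymethoxy)phenyl]-2-(hydroxymethyl)-2,3-dihydro-1,4-benzodioxin-6-yl]prop-2-enal
Conditions: 14 (1.2 equiv), toluene, 80 °C
Reagents that add atoms: none
Why: Wittig olefination with the stabilised formylmethylene ylide should give the (E)-enal, the free primary alcohol and the acetal being inert to this neutral reagent, and a small excess of ylide with monitoring limits a second homologation.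

Step 11
Reactants: 15 (2E)-3-[(2S,3S)-3-[3,5-dimethoxy-4-(methoxymethoxy)phenyl]-2-(hydroxymethyl)-2,3-dihydro-1,4-benzodioxin-6-yl]prop-2-enal
Product: 16 (2E)-3-[(2S,3S)-3-(4-hydroxy-3,5-dimethoxyphenyl)-2-(hydroxymethyl)-2,3-dihydro-1,4-benzodioxin-6-yl]prop-2-enal
Conditions: 2 M HCl (aq), THF, 40 °C
Reagents that add atoms: none
Why: Acid-catalysed acetal hydrolysis should remove the methoxymethyl group from the hindered ring C phenol under aqueous conditions that do not acetalise the enal and are too mild to ionise the C3–O4 benzylic ether, so both stereocentres are kept.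

Compound list
1 | syringaldehyde (4-hydroxy-3,5-dimethoxybenzaldehyde) | COc1cc(C=O)cc(OC)c1O | starting material
2 | 3,5-dimethoxy-4-(methoxymethoxy)benzaldehyde | COCOc1c(OC)cc(C=O)cc1OC | intermediate
3 | triethyl phosphonoacetate | CCOC(=O)CP(=O)(OCC)OCC | starting material
4 | ethyl (2E)-3-[3,5-dimethoxy-4-(methoxymethoxy)phenyl]prop-2-enoate | CCOC(=O)/C=C/c1cc(OC)c(OCOC)c(OC)c1 | intermediate
5 | (2E)-3-[3,5-dimethoxy-4-(methoxymethoxy)phenyl]prop-2-en-1-ol | OC/C=C/c1cc(OC)c(OCOC)c(OC)c1 | intermediate
6 | [(2R,3R)-3-[3,5-dimethoxy-4-(methoxymethoxy)phenyl]oxiran-2-yl]methanol | OC[C@H]1O[C@@H]1c1cc(OC)c(OCOC)c(OC)c1 | intermediate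
7 | 3,4-dihydroxybenzaldehyde | O=Cc1ccc(O)c(O)c1 | starting material
8 | 3-hydroxy-4-(prop-2-en-1-yloxy)benzaldehyde | C=CCOc1ccc(C=O)cc1O | intermediate
9 | 3-{[(1S,2R)-1-[3,5-dimethoxy-4-(methoxymethoxy)phenyl]-2,3-dihydroxypropyl]oxy}-4-(prop-2-en-1-yloxy)benzaldehyde | OC[C@@H](O)[C@@H](Oc1cc(C=O)ccc1OCC=C)c1cc(OC)c(OCOC)c(OC)c1 | intermediate
10 | (2R,3S)-3-[3,5-dimethoxy-4-(methoxymethoxy)phenyl]-3-[5-formyl-2-(prop-2-en-1-yloxy)phenoxy]-2-hydroxypropyl 4-methylbenzenesulfonate | Cc1ccc(cc1)S(=O)(=O)OC[C@@H](O)[C@@H](Oc1cc(C=O)ccc1OCC=C)c1cc(OC)c(OCOC)c(OC)c1 | intermediate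
11 | 3-{(S)-[3,5-dimethoxy-4-(methoxymethoxy)phenyl][(2R)-oxiran-2-yl]methoxy}-4-(prop-2-en-1-yloxy)benzaldehyde | COc1cc([C@H](Oc2cc(C=O)ccc2OCC=C)[C@H]2CO2)cc(OC)c1OCOC | intermediate
12 | 4-hydroxy-3-{(S)-[3,5-dimethoxy-4-(methoxymethoxy)phenyl][(2R)-oxiran-2-yl]methoxy}benzaldehyde | COc1cc([C@H](Oc2cc(C=O)ccc2O)[C@H]2CO2)cc(OC)c1OCOC | intermediate
13 | (2S,3S)-3-[3,5-dimethoxy-4-(methoxymethoxy)phenyl]-2-(hydroxymethyl)-2,3-dihydro-1,4-benzodioxine-6-carbaldehyde | COc1cc([C@@H]2Oc3cc(C=O)ccc3O[C@H]2CO)cc(OC)c1OCOC | intermediate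
14 | (triphenylphosphoranylidene)acetaldehyde | O=CC=P(c1ccccc1)(c1ccccc1)c1ccccc1 | starting material
15 | (2E)-3-[(2S,3S)-3-[3,5-dimethoxy-4-(methoxymethoxy)phenyl]-2-(hydroxymethyl)-2,3-dihydro-1,4-benzodioxin-6-yl]prop-2-enal | COc1cc([C@@H]2Oc3cc(/C=C/C=O)ccc3O[C@H]2CO)cc(OC)c1OCOC | intermediate
16 | (2E)-3-[(2S,3S)-3-(4-hydroxy-3,5-dimethoxyphenyl)-2-(hydroxymethyl)-2,3-dihydro-1,4-benzodioxin-6-yl]prop-2-enal | COc1cc([C@@H]2Oc3cc(/C=C/C=O)ccc3O[C@H]2CO)cc(OC)c1O | target

Total step count: 11. Longest linear sequence: 10 steps (steps 1–4 and 6–11, from syringaldehyde 1 to target 16).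

Steps most likely to fail

Step 9 (key step). The phenoxide is a weak nucleophile because of the para formyl group. It may attack the less hindered terminal epoxide carbon to give a seven-membered ring, or the epoxide of a second molecule, faster than it closes onto the hindered inner carbon. The fallback makes the same O1–C2 bond with the same inversion by an intramolecular Mitsunobu etherification and sets out from diol 9. TBSCl and imidazole in CH2Cl2 at 0 °C should silylate only the primary hydroxyl to give the mono-silylated allyl diol F1. Deallylation as in step 8 (Pd(PPh3)4, N-methylaniline, THF, rt) should give the silyl-protected phenol alcohol F2. PPh3 and diisopropyl azodicarboxylate in THF (0 °C → rt) should activate the C2 hydroxyl and let the ring A phenol displace it with inversion, giving the silyl-protected benzodioxane aldehyde F3. Bu4NF buffered with AcOH in THF then removes the silyl group, and the route is rejoined at 13.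

Step 6. Base-induced epoxide migration in the epoxy alkoxide (Payne rearrangement) followed by phenoxide attack at the terminal carbon, or hydroxide competing with the phenoxide, would erode regiocontrol at C3. The fallback caps the primary hydroxyl before the opening so that no alkoxide can form, and sets out from 6. TBDPSCl and imidazole in CH2Cl2 should give the silylated epoxy alcohol F4, the bulky silyl group being chosen for its resistance to base and to migration. The phenoxide of 8 (Cs2CO3, DMF, 80 °C) should open it at the benzylic carbon with inversion to the silylated aryloxy alcohol F5. Bu4NF in THF then frees the primary hydroxyl, and the route is rejoined at 9.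

Step 10. A second olefination of the product enal by the same ylide (over-homologation to a dienal), or sluggish reaction of the electron-rich aldehyde, would lower the efficiency. The fallback builds the enal through the ester oxidation state and sets out from 13. Horner–Wadsworth–Emmons olefination with 3 (LiCl, DBU, MeCN, rt) should give the (E)-ethyl enoate F6, which cannot react further. iBu2AlH in CH2Cl2 at −78 °C should reduce it to the (E)-allylic alcohol F7. MnO2 in CH2Cl2 at rt should oxidise only the allylic hydroxyl, and the route is rejoined at 15.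

Further compounds
F1 | step 9 | 3-{[(1S,2R)-3-{[tert-butyl(dimethyl)silyl]oxy}-1-[3,5-dimethoxy-4-(methoxymethoxy)phenyl]-2-hydroxypropyl]oxy}-4-(prop-2-en-1-yloxy)benzaldehyde | CC(C)(C)[Si](C)(C)OC[C@@H](O)[C@@H](Oc1cc(C=O)ccc1OCC=C)c1cc(OC)c(OCOC)c(OC)c1
F2 | step 9 | 3-{[(1S,2R)-3-{[tert-butyl(dimethyl)silyl]oxy}-1-[3,5-dimethoxy-4-(methoxymethoxy)phenyl]-2-hydroxypropyl]oxy}-4-hydroxybenzaldehyde | CC(C)(C)[Si](C)(C)OC[C@@H](O)[C@@H](Oc1cc(C=O)ccc1O)c1cc(OC)c(OCOC)c(OC)c1
F3 | step 9 | (2S,3S)-2-({[tert-butyl(dimethyl)silyl]oxy}methyl)-3-[3,5-dimethoxy-4-(methoxymethoxy)phenyl]-2,3-dihydro-1,4-benzodioxine-6-carbaldehyde | COc1cc([C@@H]2Oc3cc(C=O)ccc3O[C@H]2CO[Si](C)(C)C(C)(C)C)cc(OC)c1OCOC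
F4 | step 6 | tert-butyl({(2R,3R)-3-[3,5-dimethoxy-4-(methoxymethoxy)phenyl]oxiran-2-yl}methoxy)diphenylsilane | CC(C)(C)[Si](c1ccccc1)(c1ccccc1)OC[C@H]1O[C@@H]1c1cc(OC)c(OCOC)c(OC)c1
F5 | step 6 | 3-{[(1S,2R)-3-{[tert-butyl(diphenyl)silyl]oxy}-1-[3,5-dimethoxy-4-(methoxymethoxy)phenyl]-2-hydroxypropyl]oxy}-4-(prop-2-en-1-yloxy)benzaldehyde | CC(C)(C)[Si](c1ccccc1)(c1ccccc1)OC[C@@H](O)[C@@H](Oc1cc(C=O)ccc1OCC=C)c1cc(OC)c(OCOC)c(OC)c1
F6 | step 10 | ethyl (2E)-3-[(2S,3S)-3-[3,5-dimethoxy-4-(methoxymethoxy)phenyl]-2-(hydroxymethyl)-2,3-dihydro-1,4-benzodioxin-6-yl]prop-2-enoate | COc1cc([C@@H]2Oc3cc(/C=C/C(=O)OCC)ccc3O[C@H]2CO)cc(OC)c1OCOC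
F7 | step 10 | (2E)-3-[(2S,3S)-3-[3,5-dimethoxy-4-(methoxymethoxy)phenyl]-2-(hydroxymethyl)-2,3-dihydro-1,4-benzodioxin-6-yl]prop-2-en-1-ol | COc1cc([C@@H]2Oc3cc(/C=C/CO)ccc3O[C@H]2CO)cc(OC)c1OCOC
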